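The data were computed on assumed constants, noise included.

Molar per hour is the unit of a rate, and the order asked is taken from rates, but the readings are in molar, so a rate has to be reckoned out of amounts.

| flask | starting material | product | time |
|---|---|---|---|
| beta | 0.100 M |  |  |
| epsilon | 0.100 M | 0.0500 M |  |
| alpha | 0.150 M |  |  |
| gamma | 0.100 M |  | 15 h |

| run | time / h | [product] / M |
|---|---|---|
| beta run | 1.0 | 0.0148 |
| beta run | 2.0 | 0.0192 |
| beta run | 3.0 | 0.0212 |
| beta run | 4.0 | 0.0222 |
| beta run | 5.0 | 0.0230 |
| beta run | 6.0 | 0.0231 |
| epsilon run | 1.0 | 0.0655 |
| epsilon run | 2.0 | 0.0687 |
| epsilon run | 3.0 | 0.0710 |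
| epsilon run | 4.0 | 0.0728 |
| epsilon run | 5.0 | 0.0728 |
| epsilon run | 6.0 | 0.0733 |
| alpha run | 1.0 | 0.0187 |
| alpha run | 2.0 | 0.0237 |
| alpha run | 3.0 | 0.0264 |
| alpha run | 4.0 | 0.0274 |
| alpha run | 5.0 | 0.0282 |
| alpha run | 6.0 | 0.0280 |

(scatter of a reading: 3 × 10⁻⁴ M)

- Overall: starting material -> product.
- Constant volume, constant temperature.
- What is held in complexes is read along with the free species.
- An order is taken over about fifteen percent of the charge, up and down.

- apparent order in [starting material] of the starting rate, round the charge of the beta run (the rate where two percent of its starting material have turned into product) (one fixed amount of product, the same in the runs compared)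
- product in the gamma run at 15 h, as a share of the starting material charged

1. The beta flask flattens well below its charge of 0.100 M: it gains 0.00640 M from 1.0 h to 3.0 h, then 0.00180 M from 3.0 h to 5.0 h. If each equal step shrinks the gain by one constant factor, a first-order approach, the gains sum to a plateau of 0.0237 M. The gamma flask has the same charge, so my answer for it is 23.7 %.

2. This first answer now goes back into the first hour. By 1.0 h the beta flask has made 62.4 % of its plateau, so that reading is closer to a finished amount than to a rate. The plateau multiplied by the first-order constant of that first-hour approach gives 0.0232 M/h. This value is the reckoned start rate, the initial rate, taken as holding while the small fixed amount of product is made.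

3. The alpha flask, reckoned the same way, has a plateau of 0.0287 M and a start rate of 0.0302 M/h. The logarithm of the rate ratio over that of the charge ratio gives my order, 0.651.

The forecast gives 0.57 and 23.5 %, holding that “the curve shapes match”. Its order is lower than mine.

The flask gives an order of 0.82 and 24.1 %.

    2 starting material ⇌ intermediate + starting material (356.0 /M/h, 2617 /M/h)
    intermediate → product (3.816 /h)
    2 starting material → homo dimer (32.94 /M/h)
    2 starting material ⇌ idle substrate dimer, settled at all times (5.540 /M)

The start rates read from the readings, 0.0232 M/h for beta and 0.0302 M/h for alpha, stand against the flask's rates of 0.025 M/h and 0.035 M/h where two percent of the beta charge has turned, and my order stays lower than the flask's. In the epsilon flask the same reckoning gives a gain plateau of 0.0237 M and a rate of 0.0252 M/h, which is 1.09 of beta's against the flask's ratio of 1.0. In the gamma flask, while starting material was present, intermediate passed to product at 3.82 /h and starting material paired to homo dimer at 32.9 /M/h, with the idle substrate dimer kept in balance at 5.54 /M. At 15 h the gamma flask holds 24.1 % of its charge as product.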